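The numbers of this flask are invented, and the outcome is calculated.

I set the closed flask zeta beside two neighbours on the same charge, the tank theta and the slow feed epsilon.

    starting material + enzyme → target + enzyme, rate k1*[starting material]*[enzyme]/(1 + ([starting material]/Km1) + ([target]/Kp1)) (Km1 = 5.60 mM, Kp1 = 0.419 mM, k1 = 51400 /M/s)
    2 enzyme → spent catalyst (k2 = 13800 /M/min)
    starting material → uncatalysed product (k3 = 0.0909 /min)

| flask | starting material | enzyme | remark | time |
|---|---|---|---|---|
| theta | 0.050 M | 0.01 mol% | one stirred flow tank at steady state, fed with the mixture as stated, mean residence time 2.0 h |  |
| zeta | 0.050 M | 0.01 mol% | a closed flask charged with all of it at once and left for 2.0 h | 2.0 h |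
| epsilon | 0.050 M (fed, over 1.60 h) | 0.01 mol% | all but starting material at the start; starting material goes in evenly over 1.60 h, the run ends at 2.0 h | 2.0 h |

- for a step with 2 of a species take k times the square, and two of it per event
- the stated concentrations are those of everything mixed, before any reaction; amounts are the same in each set-up
- the feed brings no volume worth counting
- run time (zeta): 2.0 h

- the set-up with the highest share of target in all that became target or uncatalysed product, at the outlet or at the end ("none" if the first two lie within 2 percentage points) (theta / zeta / epsilon / none)
- share of target in all that became target or uncatalysed product, at the outlet or at the end, theta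
- share of target in all that became target or uncatalysed product, at the outlet or at the end, zeta
- share of target in all that became target or uncatalysed product, at the outlet or at the end, epsilon

I reckoned zeta by hand. Let A, P and U be starting material, target and uncatalysed product, and C the enzyme. Let kE and kU be the constants of the enzyme step and the uncatalysed step, and Km and Kp those of the rate law. One rate over the other gave the selectivity factor:

dP/dU = Pb/(Kp + P + Kp·A/Km), with Pb = Kp·kE·C/kU

On fresh enzyme of 0.00500 mM, Pb was 71.1 mM. I called Pb the break-even target: the target at which, with little A about, both steps run level. It stood higher than the charge cA of 0.050 M.

The run of 2.0 h was far longer than the 11.0 min lifetime of A by the uncatalysed step alone, so I set U = cA − P. I dropped the small terms and integrated: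

P·P = 2·Pb·(cA − P)

From above, enzyme kept fresh gave a share P/cA of 78.4%.

From below, I let the enzyme die. Its first half-life by its own step was 7.25 min, a little shorter than the 7.63 min half-life of A by the uncatalysed step alone. Enzyme frozen at its level after one lifetime of A by that step, 0.00199 mM, gave Pb = 28.2 mM and a share of 63.9%. That floor was a judgement, not a strict bound, since some A outlasts that moment.

The forecast named zeta, with 42.5% for theta, 70% for zeta and 45% for epsilon, holding that “the batch wins by putting all the starting material in front of fresh enzyme”. Its zeta figure lay inside my bracket.

The simulation gave zeta as best, with 42.6% for theta, 70.4% for zeta and 43.0% for epsilon.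

Zeta's reading lay inside the bracket, and its break-even target began at 71.1 mM, above the charge of 0.050 M. Theta's steady enzyme works out at 0.00109 mM, which puts its break-even target at 15.5 mM, below the charge. Taken at theta's outlet state, the ratio reads P·P = Pb·(cA − P), without the factor 2, and gives 42.2% against the 42.6% of theta.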